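## Retrosynthetic overview

1. Target 8 is methyl (−)-shikimate with an acetate on O3 and (R)-2-methylbutanoates on O4 and O5. C3–C5 (3R,4S,5R) come with (−)-shikimic acid 1, and both side-chain centres (R,R) come with (R)-2-methylbutanoic acid 4.
2. Key disconnection: the O4–C(=O) bond and the acetate C=O are made together. The 3,4-O-ethylidene acetal 5 and free acid 4 are joined by an anodic dehydrogenative acetal/acid coupling that loses only H2.
3. The O5–C(=O) bond comes from Steglich esterification of 3 with 4. The acetal and the methyl ester are installed in one pot from 1.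
4. Rings: the cyclohexene is bought. The only ring formed is the temporary cis-fused dioxolane, closed in step 1 and opened in step 3.

Assumption: 1 and 4 are bought as catalogue chemicals. The acetal carbon of 3 and 5 is an epimer mixture and is left undefined in the SMILES, because step 3 destroys it.

## Route

Step 1
Reactants: 1 (−)-shikimic acid
Product: 3 methyl 3,4-O-ethylidene-shikimate (epimer mixture at the acetal carbon), via methyl shikimate 2 (not isolated)
Conditions: MeOH, TsOH·H2O (5 mol %), reflux, 12 h; evaporate; MeCH(OMe)2 (3 equiv), MeCN, rt, 3 h; Et3N quench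
Reagents that add atoms: methanol CO; acetaldehyde dimethyl acetal CC(OC)OC
Why: Fischer esterification followed by acid-catalysed transacetalisation, in which only the cis-3,4-diol can close an unstrained cis-fused dioxolane (the 4,5-diol is trans-diequatorial), no ring C–O bond is broken so 3R,4S,5R are kept, and the new acetal carbon is erased in step 3.

Step 2
Reactants: 3 methyl 3,4-O-ethylidene-shikimate; 4 (R)-2-methylbutanoic acid
Product: 5 methyl 3,4-O-ethylidene-5-O-[(R)-2-methylbutanoyl]shikimate
Conditions: 4 (1.3 equiv), DCC (1.4 equiv), DMAP (10 mol %), CH2Cl2, 0 °C to rt, 6 h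
Reagents that add atoms: (R)-2-methylbutanoic acid 4 CC[C@@H](C)C(=O)O
Why: Steglich esterification of the only free hydroxyl forms the O5–acyl bond, so C5 and the bought (R)-α-carbon are untouched, and catalytic DMAP at low temperature is the usual epimerisation-free protocol for 2-methylbutanoates, with acetal and enoate inert.

Step 3
Reactants: 5 methyl 3,4-O-ethylidene-5-O-[(R)-2-methylbutanoyl]shikimate; 4 (R)-2-methylbutanoic acid
Product: 8 methyl (3R,4S,5R)-3-acetoxy-4,5-bis{[(2R)-2-methylbutanoyl]oxy}cyclohex-1-ene-1-carboxylate (target), via dioxolan-2-ylium cation 6 (not isolated), via acyloxy orthoester 7 (not isolated)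
Conditions: (+)RVC | Pt(−), undivided cell, 5 mA, 2.4 F mol−1, Cl4NHPI (20 mol %), 2,6-lutidine (0.5 equiv), 4 (3 equiv), Bu4NBF4 (0.1 M), dry MeCN, 3 Å MS, Ar, 25 °C; then PPTS (10 mol %), 45 °C, 2 h
Reagents that add atoms: (R)-2-methylbutanoic acid 4 CC[C@@H](C)C(=O)O
Why: Proposed new method: the anodically generated tetrachlorophthalimide-N-oxyl abstracts the most hydridic C–H of 5 (the acetal C–H between two oxygens, whereas C3–H is pseudo-equatorial, lies near the nodal plane of an electron-poor enoate and is polarity-mismatched), the dioxolan-2-yl radical is oxidised at once to cation 6, un-ionised 4 (carboxylic acids stay protonated beside lutidine in MeCN, which suppresses both Kolbe oxidation and SN2 opening by carboxylate) adds at C2 to give 7, and pyridinium-acid-catalysed, stereoelectronically controlled cleavage of the C2–O4 (equatorial) bond leaves the acetate on pseudo-axial O3 while the freed O4–H takes the 2-methylbutanoyl group from the O-alkylated mixed anhydride through a seven-membered transition state, so no carbinol C–O bond breaks, C3 and C4 keep their configuration and H2 leaves at the cathode; the closest known reaction types are anodic alkoxylation of cyclic acetals to orthoesters, N-oxyl-mediated oxidation of acetals to hydroxy esters, axial-ester-selective opening of cyclic orthoesters (the same O4-selective cleavage is seen in reductive opening of shikimate 3,4-ketals to 3-O-alkyl ethers), and the ortho-diacetate pathway that gives cis-diacetates in acetate-free acetolysis of trans-2-acetoxycyclohexyl sulfonates.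

## Compound list

1 | (−)-shikimic acid, (3R,4S,5R)-3,4,5-trihydroxycyclohex-1-ene-1-carboxylic acid | O[C@@H]1[C@H](O)C=C(C(=O)O)C[C@H]1O | starting material
2 | methyl shikimate (3R,4S,5R) | O[C@@H]1[C@H](O)C=C(C(=O)OC)C[C@H]1O | intermediate
3 | methyl 3,4-O-ethylidene-shikimate (cis-fused dioxolane on O3/O4, free 5-OH, acetal carbon epimeric) | CC1O[C@@H]2[C@H](O1)C=C(C(=O)OC)C[C@H]2O | intermediate
4 | (R)-2-methylbutanoic acid | CC[C@@H](C)C(=O)O | starting material
5 | methyl 3,4-O-ethylidene-5-O-[(R)-2-methylbutanoyl]shikimate | CC1O[C@@H]2[C@H](O1)C=C(C(=O)OC)C[C@H]2OC(=O)[C@H](C)CC | intermediate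
6 | 2-methyl-1,3-dioxolan-2-ylium cation bridging O3/O4 of the 5-O-acyl shikimate | C[C+]1O[C@@H]2[C@H](O1)C=C(C(=O)OC)C[C@H]2OC(=O)[C@H](C)CC | intermediate
7 | 2-methyl-2-[(R)-2-methylbutanoyloxy]-1,3-dioxolane (acyloxy orthoester) on O3/O4 of the 5-O-acyl shikimate | CC[C@@H](C)C(=O)OC1(C)O[C@@H]2[C@H](O1)C=C(C(=O)OC)C[C@H]2OC(=O)[C@H](C)CC | intermediate
8 | methyl (3R,4S,5R)-3-acetoxy-4,5-bis{[(2R)-2-methylbutanoyl]oxy}cyclohex-1-ene-1-carboxylate | CC[C@@H](C)C(=O)O[C@@H]1[C@H](OC(C)=O)C=C(C(=O)OC)C[C@H]1OC(=O)[C@H](C)CC | target

## Step count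

Total step count: 3 (step 1 is a two-stage one-pot operation).
Longest linear sequence: 3 steps, 1 → 3 → 5 → 8.

## Steps most likely to fail

**1. Step 3 (the new step).** Several things can go wrong:
- Hydrogen abstraction may occur at C3–H or C6–H, or be slow for the acetal epimer whose C–H points into the concave face.
- Orthoester 7 may fail to collapse.
- Cation 6 may be opened at allylic C3 with inversion.
- Cation 6 may be attacked at C4 by the trans 5-ester (acyloxonium migration).
- The acyl groups may end up interchanged on O3 and O4.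

The fallback uses known chemistry only. It sets out from 2, isolated after the first stage of step 1, and comes back at 8. Trimethyl orthoacetate with catalytic TsOH in CH2Cl2 converts the cis-diol into methyl 3,4-O-(1-methoxyethylidene)shikimate F1. DCC/DMAP with 4 gives methyl 3,4-O-(1-methoxyethylidene)-5-O-[(R)-2-methylbutanoyl]shikimate F2. Aqueous 80 % AcOH at rt opens the orthoester by the axial-ester rule to methyl 3-O-acetyl-5-O-[(R)-2-methylbutanoyl]shikimate F3. A second Steglich esterification with pre-activated 4 at 0 °C, fast enough to outrun acetyl migration, acylates O4 and gives 8.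

**2. Step 1.** The telescoped acid sequence may leave unesterified acid. It may also give 5-O-(1-methoxyethyl) mixed acetals and an unfavourable epimer ratio. The fallback sets out from 1 and comes back at 3, reversing the order and changing the ester-forming mechanism. The free acid is acetalised first (MeCH(OMe)2, TsOH, DMF, rt) to 3,4-O-ethylidene-shikimic acid F4. Its carboxylate is then alkylated by SN2 with MeI/K2CO3 in DMF, so the acetal never meets acidic methanol.

**3. Step 2.** Activation of 4 may cause slight α-epimerisation through the acylpyridinium/ketene channel, or be diverted to N-acylurea. The fallback sets out from 2 and comes back at 5. It makes the C5–O bond with the unactivated carboxylate as nucleophile, so the α-carbon cannot epimerise.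
- Mitsunobu cyclodehydration (PPh3, DIAD, THF, 0 °C) gives methyl (1S,5R,6R)-5-hydroxy-7-oxabicyclo[4.1.0]hept-3-ene-3-carboxylate F5. The epoxide oxygen is O4, cis to the 3-OH, and C5 is inverted.
- A buffered caesium carboxylate (4, 3 equiv; Cs2CO3, 0.5 equiv; DMF, 70 °C) opens the epoxide at C5, as azide does with the related 3-O-alkyl 4,5-epoxides. The second inversion restores 5R and gives methyl 5-O-[(R)-2-methylbutanoyl]shikimate F6.
- MeCH(OMe)2 with catalytic TsOH then closes the 3,4-acetal to give 5.

## Further compounds

F1 | step 3 | methyl 3,4-O-(1-methoxyethylidene)shikimate | COC1(C)O[C@@H]2[C@H](O1)C=C(C(=O)OC)C[C@H]2O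
F2 | step 3 | methyl 3,4-O-(1-methoxyethylidene)-5-O-[(R)-2-methylbutanoyl]shikimate | COC1(C)O[C@@H]2[C@H](O1)C=C(C(=O)OC)C[C@H]2OC(=O)[C@H](C)CC
F3 | step 3 | methyl 3-O-acetyl-5-O-[(R)-2-methylbutanoyl]shikimate | O[C@@H]1[C@H](OC(C)=O)C=C(C(=O)OC)C[C@H]1OC(=O)[C@H](C)CC
F4 | step 1 | 3,4-O-ethylidene-shikimic acid | CC1O[C@@H]2[C@H](O1)C=C(C(=O)O)C[C@H]2O
F5 | step 2 | methyl (1S,5R,6R)-5-hydroxy-7-oxabicyclo[4.1.0]hept-3-ene-3-carboxylate | O[C@@H]1C=C(C(=O)OC)C[C@@H]2O[C@H]12
F6 | step 2 | methyl 5-O-[(R)-2-methylbutanoyl]shikimate | O[C@@H]1[C@H](O)C=C(C(=O)OC)C[C@H]1OC(=O)[C@H](C)CC
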